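## Structural features

The target is a furanoheliangolide. A ten-membered carbocycle (C1–C10, germacrane numbering) is bridged by oxygen between C3 and C10, so that the C1 ketone, C2=C3, the bridging oxygen and the quaternary C10 (methyl C14) form a 3(2H)-furanone spanned by the six-carbon handle C4–C9. A trans-fused α-methylene-γ-butyrolactone (C12 carbonyl, C11=C13) sits on C6/C7, C8 carries a methacrylate, and the Z trisubstituted C4=C5 alkene carries the C15 hydroxymethyl group. Three stereocentres are contiguous (C6, C7, C8, all R); the fourth, quaternary C10 (R), is separated from them by the C9 methylene and lies across the flat furanone from C4. The fragile groups are the two Michael acceptors (C11=C13 and the methacrylate), the allylic lactone C6–O bond, the doubly allylic C7–H, the free primary allylic alcohol, and the furanone, whose ring oxygen is a vinylogous carboxylate leaving group β to C8. The real difficulty is to close the strained bridged ring with a Z alkene, to relate C6–C8 to the remote C10, and to keep the electrophilic groups intact in the last steps. The feature used by the key step is the array C15–OH / Z C4=C5 / lactone C6–O. This 1,4-dioxygenated allyl unit is what a C4 spiro-epoxide with a C5=C6 alkene gives when it is opened at C6 by the C12 carboxylate held on C7.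

## Logic of the disconnections

30 to 29. The lactone C6–O bond is cut, C4=C5 is moved to C5=C6 and O15 is closed onto C4 as a spiro-epoxide. This removes the lactone ring and the C6 stereocentre, leaves O15 unprotected and puts no step after the key step. The forward step needs the (4R) epoxide, a catalyst that ionizes only the vinyl epoxide, and neutral conditions.

29 to 28 to 26. The C12 acid is masked as a 2-(trimethylsilyl)ethyl ester and the C8–O acyl bond to 27 is cut. The ester can be removed by fluoride without acid, base or metal. The methacrylate is attached only after ring closure, because before it the C8 ester and the C7 vinyl group would close a six-membered unsaturated lactone by metathesis. The forward steps must spare the epoxide and both acrylic units.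

26 to 25. The C5=C6 double bond is cut (ring-closing metathesis). Both partners are then simple vinyl groups, and the bridged ring can only hold the Z alkene. The macrocycle becomes an acyclic triene. The forward step needs high dilution and suppression of olefin migration at C7.

25 to 17 and 23. The C7–C8 bond is cut. One union then creates C7, C8, the C6 vinyl group and the α-methylene carboxyl unit. The forward step needs the 7,8-syn relationship and tolerance of the epoxide and the β-alkoxy aldehyde. Its facial sense relative to C10 is the weak point of the plan.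

23 to 22 to 20 and 21, and 20 to 18 and 19. The C13–Br bond (with allylic transposition), the C7–C11 bond and the ester C–O bond are cut. This leads to three commercial compounds. The forward steps need the conjugated (Z)-bromide.

17 to 16 to 12 and 5. After adjustment of the C8 oxidation level, the furanone O10–C3 bond and the C1–C2 bond are cut. The furanone then comes from an α′-hydroxy ynone under mild base, so the vinyl epoxide can be present already and no electrophilic 5-acyl furanone is ever made. The forward step needs single addition of the acetylide to the lactone.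

12 to 10 to 9 to 8 to 6 and 7. The C5=C6 bond (methylenation), the epoxide C–O bonds (asymmetric epoxidation of an allylic alcohol) and the C3–C4 bond (sp–sp2 coupling) are cut. C4 is thus set by a reagent on a small acyclic alcohol. It is not left to an ylide addition on a macrocyclic dienone, whose face is unpredictable and whose γ-hydrogen at C7 is acidic.

5 to 4 to 2 to 1. The O–Si bond and the lactone C–O bond are cut and the primary alcohol is returned to the acid. C10 is taken unchanged from the chiral pool. The forward steps need differentiation of the two carboxyl groups of 1.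

## Other disconnections considered

Alternative 1: The C3 and C8 carbonyl groups of the ten-membered trione A2 are reconnected as the ring-fusion glycol of the cis-decalin A1. In the forward direction Pb(OAc)4 cleaves the C3–C8 bond of A1, each carbinol becomes a ketone and the carbocycle opens.
- In favour: the ring arises by fragmentation, so no high-dilution closure is needed. The C4=C5 geometry is inherited from a cyclohexene and is Z by construction. C6 and C7 can be set with six-membered-ring control.
- Against: A2 is far from 30. The C1/C3 diketone must be cyclodehydrated onto O10, the C8 ketone reduced from the right face, C8 acylated and O15 unmasked. In A2 the C7 hydrogen is α to the C8 ketone and the lactone oxygen is β to it, so enolization threatens epimerization at C7 and β-elimination of the lactone. A1 needs five stereocentres on a decalin, the quaternary C10 among them.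
- Comparison: on alkene geometry the two plans are equal, since both enforce Z by a ring. On the ring-forming event the alternative is the better. On mechanism the chosen plan is safer at C6–C8, because it never places a ketone next to C7. On step economy after the key step the chosen plan is better (none against at least four).

Alternative 2: The C4=C5 double bond is cut. In the forward direction ring-closing metathesis of the diene A3 (C6 vinyl group and the 1,1-disubstituted C4 alkene on the furanone) gives A4.
- In favour: lactone, C6, C7 and C8 are in place before the ring is closed, so C6 does not depend on a stereospecific transposition; on this point the alternative is the better. No epoxide is carried, and the alkene formed is the final one.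
- Against: a trisubstituted alkene must form inside the strained ring from a hindered 1,1-disubstituted partner. A4 lacks C13, so the methylene group must be added late by enolate chemistry on the lactone, next to a base-sensitive furanone. Desilylation at O8, acylation and desilylation at O15 follow, at least five operations in all.
- Comparison: both plans close the ring by metathesis and are equal in kind; the chosen plan closes the easier disubstituted alkene. Mechanistically the alternative is simpler at C6. On step economy the chosen plan is better, because its key step ends the synthesis.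

Alternative 3: The C9–C10 bond is cut. In the forward direction (NH4)2Ce(NO3)6 oxidizes A5, in which a 3-silyloxyfuran and the C8 enol ether are joined through a diisopropylsilyl group; C9 bonds to C10 and the 8-oxo core A6 results.
- In favour: the quaternary centre and the carbocycle arise in one C–C bond formation from fragments joined only through O–Si bonds. In convergence the alternative is the better.
- Against: the configuration at C10 would rest on the face of the furan attacked in a macrocyclic transition state. The one-electron oxidation generates radical character next to an α-methylene lactone, a good radical acceptor, and next to an electron-rich trisubstituted alkene. A6 again has a C8 ketone flanked by C7–H, and needs reduction, acylation and desilylation.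
- Comparison: both plans form the ring and one stereocentre in a single step and are equal in that. The alternative is better in convergence. The chosen plan is better in stereochemical predictability (C10 from the chiral pool, C6 by a stereospecific mechanism) and in tolerance of functional groups. After the key step it needs no step against three.

Key step: step 17

Remark 1: atom labels C1–C15 are those of the germacrane skeleton. The target is read as 4Z,6R,7R,8R,10R and 29 as 4R,5Z,7R,8R,10R; this pair is consistent with a double-inversion course, so neither structure needed correction.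

Remark 2 (assumption): the two 7,8-syn adducts of step 13, which differ in their sense relative to C10, are taken to be separable by chromatography.

Step 1
Reactants: 1 (R)-citramalic acid
Product: 2 2-[(4R)-2,2,4-trimethyl-5-oxo-1,3-dioxolan-4-yl]acetic acid
Conditions: 2,2-dimethoxypropane, TsOH·H2O (cat.), CH2Cl2, rt
Reagents that add atoms: 2,2-dimethoxypropane, COC(C)(C)OC
Why: Acid-catalysed acetal exchange; the α-hydroxy acid closes the five-membered dioxolanone and leaves the distal carboxyl free, as in the malic acid series. C10 is not touched.

Step 2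
Reactants: 2 2-[(4R)-2,2,4-trimethyl-5-oxo-1,3-dioxolan-4-yl]acetic acid
Product: 4 (3R)-3-hydroxy-3-methyloxolan-2-one, via hydroxyethyl dioxolanone 3 (not isolated)
Conditions: BH3·SMe2, THF, 0 °C to rt; MeOH; then TsOH·H2O (cat.), CH2Cl2, rt
Reagents that add atoms: none
Why: Borane reduces the free acid in preference to the dioxolanone; acid-catalysed translactonization of the primary alcohol onto the dioxolanone carbonyl then expels acetone and gives the α-hydroxy lactone.

Step 3
Reactants: 4 (3R)-3-hydroxy-3-methyloxolan-2-one
Product: 5 (3R)-3-methyl-3-(trimethylsilyloxy)oxolan-2-one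
Conditions: Me3SiCl, imidazole, CH2Cl2, 0 °C to rt
Reagents that add atoms: chlorotrimethylsilane, C[Si](C)(C)Cl
Why: Silylation of the tertiary alcohol, so that no acidic proton consumes the acetylide in step 8.

Step 4
Reactants: 6 2-bromoprop-2-en-1-ol; 7 ethynyltrimethylsilane
Product: 8 2-methylidene-4-(trimethylsilyl)but-3-yn-1-ol
Conditions: PdCl2(PPh3)2 (2 mol %), CuI (4 mol %), iPr2NH, THF, rt
Reagents that add atoms: none
Why: Sonogashira coupling of a vinyl bromide with a terminal alkyne; the free allylic alcohol is tolerated. This forms the C3–C4 bond.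

Step 5
Reactants: 8 2-methylidene-4-(trimethylsilyl)but-3-yn-1-ol
Product: 9 [(2R)-2-[(trimethylsilyl)ethynyl]oxiran-2-yl]methanol
Conditions: Ti(OiPr)4 (10 mol %), D-(−)-diethyl tartrate (12 mol %), t-BuOOH, 4 Å molecular sieves, CH2Cl2, −20 °C
Reagents that add atoms: tert-butyl hydroperoxide, CC(C)(C)OO
Why: Sharpless asymmetric epoxidation of a 2-substituted allylic alcohol. With the D-(−)-tartrate, oxygen is delivered to the face that gives the (R)-epoxy alcohol, which fixes the later C4 by reagent control.

Step 6
Reactants: 9 [(2R)-2-[(trimethylsilyl)ethynyl]oxiran-2-yl]methanol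
Product: 10 (2S)-2-[(trimethylsilyl)ethynyl]oxirane-2-carbaldehyde
Conditions: Dess–Martin periodinane, NaHCO3, CH2Cl2, 0 °C to rt
Reagents that add atoms: none
Why: Buffered periodinane oxidation of the primary alcohol. The α-carbon is quaternary and cannot epimerize; the descriptor changes only through the priority rules.

Step 7
Reactants: 10 (2S)-2-[(trimethylsilyl)ethynyl]oxirane-2-carbaldehyde
Product: 12 (2S)-2-ethenyl-2-ethynyloxirane, via silylated enyne epoxide 11 (not isolated)
Conditions: Ph3PCH3Br, KN(SiMe3)2, THF, −78 to 0 °C; then K2CO3, MeOH, 0 °C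
Reagents that add atoms: methyltriphenylphosphonium bromide, C[P+](c1ccccc1)(c1ccccc1)c1ccccc1.[Br-]
Why: Wittig methylenation of the non-enolizable aldehyde, then base-mediated protodesilylation of the alkynylsilane. The volatile product is taken on as a dried, assayed solution.

Step 8
Reactants: 12 (2S)-2-ethenyl-2-ethynyloxirane; 5 (3R)-3-methyl-3-(trimethylsilyloxy)oxolan-2-one
Product: 16 (2R)-5-[(2R)-2-ethenyloxiran-2-yl]-2-(2-hydroxyethyl)-2-methylfuran-3(2H)-one, via lithium acetylide 13 (not isolated), via silyloxy ynone 14 (not isolated), via dihydroxy ynone 15 (not isolated)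
Conditions: n-BuLi, THF, −78 °C; 5, −78 to −40 °C; AcOH; then K2CO3 (cat.), MeOH, 0 °C to rt
Reagents that add atoms: none
Why: Acylation of a lithium acetylide by a lactone; the lithium lactolate does not collapse in the cold, so addition stops at the ynone stage. Methanolysis of the silyl ether frees the tertiary hydroxyl, which closes the 3(2H)-furanone by 5-endo-dig oxa-Michael addition, a standard cyclization of α′-hydroxy ynones. No stereocentre is touched.

Step 9
Reactants: 16 (2R)-5-[(2R)-2-ethenyloxiran-2-yl]-2-(2-hydroxyethyl)-2-methylfuran-3(2H)-one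
Product: 17 2-[(2R)-5-[(2R)-2-ethenyloxiran-2-yl]-2-methyl-3-oxo-2,3-dihydrofuran-2-yl]acetaldehyde
Conditions: Dess–Martin periodinane, NaHCO3, CH2Cl2, 0 °C
Reagents that add atoms: none
Why: Buffered, non-basic oxidation gives the C8 aldehyde. It is used at once, because the furanone oxygen is a β-leaving group.

Step 10
Reactants: 18 acryloyl chloride; 19 2-(trimethylsilyl)ethanol
Product: 20 2-(trimethylsilyl)ethyl acrylate
Conditions: Et3N, CH2Cl2, 0 °C
Reagents that add atoms: none
Why: Acylation of a primary alcohol by an acid chloride. The ester group is chosen so that C12 can later be unmasked by fluoride.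

Step 11
Reactants: 20 2-(trimethylsilyl)ethyl acrylate; 21 acrolein
Product: 22 2-(trimethylsilyl)ethyl 3-hydroxy-2-methylidenepent-4-enoate (racemic)
Conditions: DABCO (0.3 equiv), 1,4-dioxane–H2O, rt
Reagents that add atoms: none
Why: Morita–Baylis–Hillman reaction of an acrylate with an enal. The carbinol centre is lost in the next step, so the racemate suffices.

Step 12
Reactants: 22 2-(trimethylsilyl)ethyl 3-hydroxy-2-methylidenepent-4-enoate
Product: 23 2-(trimethylsilyl)ethyl (2Z)-2-(bromomethyl)penta-2,4-dienoate
Conditions: N-bromosuccinimide, Me2S, CH2Cl2, 0 °C to rt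
Reagents that add atoms: N-bromosuccinimide, O=C1CCC(=O)N1Br
Why: Bromination of a Baylis–Hillman alcohol with allylic transposition through the alkoxysulfonium salt; it gives the conjugated bromide with the vinyl group trans to the ester. A regioisomeric bromide would converge on the same pentadienyl metal in step 13.

Step 13
Reactants: 17 2-[(2R)-5-[(2R)-2-ethenyloxiran-2-yl]-2-methyl-3-oxo-2,3-dihydrofuran-2-yl]acetaldehyde; 23 2-(trimethylsilyl)ethyl (2Z)-2-(bromomethyl)penta-2,4-dienoate
Product: 25 2-(trimethylsilyl)ethyl (3R,4R)-3-ethenyl-5-[(2R)-5-[(2R)-2-ethenyloxiran-2-yl]-2-methyl-3-oxo-2,3-dihydrofuran-2-yl]-4-hydroxy-2-methylidenepentanoate, via allylindium bromide 24 (not isolated)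
Conditions: In powder, THF–H2O, rt
Reagents that add atoms: none
Why: Indium-mediated Barbier allylation. The organoindium reacts at C7 through a six-membered chair in which the vinyl group, cis to CH2In, is axial, which gives the 7,8-syn relationship. The facial sense relative to C10 is under weak substrate control only, so the (7R,8R) adduct 25 is separated from its 7,8-bis-epimer.

Step 14
Reactants: 25 2-(trimethylsilyl)ethyl (3R,4R)-3-ethenyl-5-[(2R)-5-[(2R)-2-ethenyloxiran-2-yl]-2-methyl-3-oxo-2,3-dihydrofuran-2-yl]-4-hydroxy-2-methylidenepentanoate
Product: 26 2-(trimethylsilyl)ethyl (4R,5Z,7R,8R,10R)-4,15:3,10-diepoxy-8-hydroxy-1-oxogermacra-2,5,11(13)-trien-12-oate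
Conditions: second-generation Hoveyda–Grubbs catalyst RuCl2(H2IMes)(=CH-C6H4-2-OiPr) (15 mol %), 1,4-benzoquinone (30 mol %), toluene (1 mM), 80 °C
Reagents that add atoms: none
Why: Ring-closing metathesis of the two vinyl groups; the electron-poor 1,1-disubstituted C11=C13 alkene is much less reactive. The furanone-bridged ring can hold only the Z alkene. Benzoquinone suppresses hydride-mediated migration at the doubly allylic C7.

Step 15
Reactants: 26 2-(trimethylsilyl)ethyl (4R,5Z,7R,8R,10R)-4,15:3,10-diepoxy-8-hydroxy-1-oxogermacra-2,5,11(13)-trien-12-oate; 27 methacrylic anhydride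
Product: 28 2-(trimethylsilyl)ethyl (4R,5Z,7R,8R,10R)-4,15:3,10-diepoxy-8-(2-methylprop-2-enoyloxy)-1-oxogermacra-2,5,11(13)-trien-12-oate
Conditions: Et3N, DMAP (cat.), CH2Cl2, 0 °C to rt
Reagents that add atoms: none
Why: DMAP-catalysed acylation of the secondary alcohol with retention at C8. It is placed after ring closure so that the methacrylate cannot close a six-membered lactone with the C7 vinyl group by metathesis.

Step 16
Reactants: 28 2-(trimethylsilyl)ethyl (4R,5Z,7R,8R,10R)-4,15:3,10-diepoxy-8-(2-methylprop-2-enoyloxy)-1-oxogermacra-2,5,11(13)-trien-12-oate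
Product: 29 (4R,5Z,7R,8R,10R)-4,15:3,10-diepoxy-8-(2-methylprop-2-enoyloxy)-1-oxogermacra-2,5,11(13)-trien-12-oic acid
Conditions: (Me2N)3S+ Me3SiF2−, DMF, 0 °C; aq. NaH2PO4 (pH 5)
Reagents that add atoms: none
Why: Fluoride-induced fragmentation of the 2-(trimethylsilyl)ethyl ester (attack at silicon, loss of ethylene). The conditions are anhydrous and close to neutral, and should spare the methacrylate and the vinyl epoxide. The acid is used without purification.

Step 17
Reactants: 29 (4R,5Z,7R,8R,10R)-4,15:3,10-diepoxy-8-(2-methylprop-2-enoyloxy)-1-oxogermacra-2,5,11(13)-trien-12-oic acid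
Product: 30 (4Z,6R,7R,8R,10R)-3,10-epoxy-15-hydroxy-8-(2-methylprop-2-enoyloxy)-1-oxogermacra-2,4,11(13)-trien-12,6-olide (the target)
Conditions: Pd(PPh3)4 (5 mol %), THF, 0 °C to rt
Reagents that add atoms: none
Why: Zerovalent palladium binds C5=C6 on the face anti to the C4–O bond and ionizes the epoxide to an anti,anti π-allyl palladium unit (C4–C5–C6) with a C15 alkoxide, which takes the proton of the C12 acid. The carboxylate then attacks C6 on the face opposite to palladium in a 5-exo closure onto the allyl terminus; this forms the C6–O bond, leaves C4=C5 and the free C15 hydroxyl, and returns the catalyst. The closest known reaction is the Pd(PPh3)4-catalysed 1,4-addition of carboxylic acids to 1,3-diene monoepoxides, which runs with net retention by double inversion. C6 (R) is therefore controlled by C4 (R): oxygen enters on the face the epoxide oxygen left, and the lactone is trans-fused. The C4=C5 alkene is Z because the ring holds C3 and C7 in the anti positions of the allyl unit. Site selectivity is secured because the epoxide is the only ionizable allylic C–O bond (the methacrylate is homoallylic). Regioselectivity is secured because attack at C4 would need a seven-membered ring at a quaternary terminus. The medium is neutral, so both acrylic units survive; low temperature and a short reaction time limit re-ionization of the allylic lactone.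

Compound list

1 | (R)-citramalic acid | OC(=O)C[C@@](C(=O)O)(C)O | starting material
2 | 2-[(4R)-2,2,4-trimethyl-5-oxo-1,3-dioxolan-4-yl]acetic acid | OC(=O)C[C@@]1(C)OC(C)(C)OC1=O | intermediate
3 | (5R)-5-(2-hydroxyethyl)-2,2,5-trimethyl-1,3-dioxolan-4-one (not isolated) | OCC[C@@]1(C)OC(C)(C)OC1=O | intermediate
4 | (3R)-3-hydroxy-3-methyloxolan-2-one | O=C1OCC[C@@]1(C)O | intermediate
5 | (3R)-3-methyl-3-(trimethylsilyloxy)oxolan-2-one | O=C1OCC[C@@]1(C)O[Si](C)(C)C | intermediate
6 | 2-bromoprop-2-en-1-ol | OCC(Br)=C | starting material
7 | ethynyltrimethylsilane | C#C[Si](C)(C)C | starting material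
8 | 2-methylidene-4-(trimethylsilyl)but-3-yn-1-ol | OCC(=C)C#C[Si](C)(C)C | intermediate
9 | [(2R)-2-[(trimethylsilyl)ethynyl]oxiran-2-yl]methanol | OC[C@]1(C#C[Si](C)(C)C)CO1 | intermediate
10 | (2S)-2-[(trimethylsilyl)ethynyl]oxirane-2-carbaldehyde | O=C[C@]1(C#C[Si](C)(C)C)CO1 | intermediate
11 | (2S)-2-ethenyl-2-[(trimethylsilyl)ethynyl]oxirane (not isolated) | C=C[C@]1(C#C[Si](C)(C)C)CO1 | intermediate
12 | (2S)-2-ethenyl-2-ethynyloxirane | C=C[C@]1(C#C)CO1 | intermediate
13 | lithium acetylide of 12 (not isolated) | C=C[C@]1(C#C[Li])CO1 | intermediate
14 | (4R)-1-[(2S)-2-ethenyloxiran-2-yl]-6-hydroxy-4-methyl-4-(trimethylsilyloxy)hex-1-yn-3-one (not isolated; in equilibrium with its lactol) | OCC[C@@](C)(O[Si](C)(C)C)C(=O)C#C[C@@]1(C=C)CO1 | intermediate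
15 | (4R)-1-[(2S)-2-ethenyloxiran-2-yl]-4,6-dihydroxy-4-methylhex-1-yn-3-one (not isolated) | OCC[C@@](C)(O)C(=O)C#C[C@@]1(C=C)CO1 | intermediate
16 | (2R)-5-[(2R)-2-ethenyloxiran-2-yl]-2-(2-hydroxyethyl)-2-methylfuran-3(2H)-one | OCC[C@@]1(C)OC(=CC1=O)[C@]2(CO2)C=C | intermediate
17 | 2-[(2R)-5-[(2R)-2-ethenyloxiran-2-yl]-2-methyl-3-oxo-2,3-dihydrofuran-2-yl]acetaldehyde | O=CC[C@@]1(C)OC(=CC1=O)[C@]2(CO2)C=C | intermediate
18 | acryloyl chloride | C=CC(=O)Cl | starting material
19 | 2-(trimethylsilyl)ethanol | OCC[Si](C)(C)C | starting material
20 | 2-(trimethylsilyl)ethyl acrylate | C=CC(=O)OCC[Si](C)(C)C | intermediate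
21 | acrolein | C=CC=O | starting material
22 | 2-(trimethylsilyl)ethyl 3-hydroxy-2-methylidenepent-4-enoate (racemic) | C=CC(O)C(=C)C(=O)OCC[Si](C)(C)C | intermediate
23 | 2-(trimethylsilyl)ethyl (2Z)-2-(bromomethyl)penta-2,4-dienoate | C=C/C=C(\CBr)C(=O)OCC[Si](C)(C)C | intermediate
24 | allylindium bromide from 23, written as the allylindium dibromide (not isolated) | C=C/C=C(\C[In](Br)Br)C(=O)OCC[Si](C)(C)C | intermediate
25 | 2-(trimethylsilyl)ethyl (3R,4R)-3-ethenyl-5-[(2R)-5-[(2R)-2-ethenyloxiran-2-yl]-2-methyl-3-oxo-2,3-dihydrofuran-2-yl]-4-hydroxy-2-methylidenepentanoate | O[C@H](C[C@@]1(C)OC(=CC1=O)[C@]2(CO2)C=C)[C@H](C=C)C(=C)C(=O)OCC[Si](C)(C)C | intermediate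
26 | 2-(trimethylsilyl)ethyl (4R,5Z,7R,8R,10R)-4,15:3,10-diepoxy-8-hydroxy-1-oxogermacra-2,5,11(13)-trien-12-oate | O[C@@H]1C[C@@]2(C)OC(=CC2=O)[C@]3(CO3)/C=C\[C@@H]1C(=C)C(=O)OCC[Si](C)(C)C | intermediate
27 | methacrylic anhydride | CC(=C)C(=O)OC(=O)C(C)=C | starting material
28 | 2-(trimethylsilyl)ethyl (4R,5Z,7R,8R,10R)-4,15:3,10-diepoxy-8-(2-methylprop-2-enoyloxy)-1-oxogermacra-2,5,11(13)-trien-12-oate | C=C(C)C(=O)O[C@@H]1C[C@@]2(C)OC(=CC2=O)[C@]3(CO3)/C=C\[C@@H]1C(=C)C(=O)OCC[Si](C)(C)C | intermediate
29 | (4R,5Z,7R,8R,10R)-4,15:3,10-diepoxy-8-(2-methylprop-2-enoyloxy)-1-oxogermacra-2,5,11(13)-trien-12-oic acid | C=C(C)C(=O)O[C@@H]1C[C@@]2(C)OC(=CC2=O)[C@]3(CO3)/C=C\[C@@H]1C(=C)C(=O)O | intermediate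
30 | (4Z,6R,7R,8R,10R)-3,10-epoxy-15-hydroxy-8-(2-methylprop-2-enoyloxy)-1-oxogermacra-2,4,11(13)-trien-12,6-olide, CNP0180483.5 | C=C(C)C(=O)O[C@@H]1C[C@@]2(C)OC(=CC2=O)/C(CO)=C\[C@H]2OC(=O)C(=C)[C@@H]21 | target

Total step count: 17. Longest linear sequence: 11 steps (steps 4–9 and 13–17, from 6 and 7).

Least certain steps

Step 17 (key step). The tethered carboxylate may fail to reach C6 on the face anti to palladium, for instance through a conformational mismatch in the bridged ring or through hindered approach of the metal to the alkene face opposite the epoxide oxygen. The π-allyl alkoxide could then revert, drift to carbonyl isomers by hydride shift, or lose configuration at C6 by palladium–palladium exchange or by re-ionization of the allylic lactone. Fallback: set out from 28 and separate ionization from lactonization. Pd(PPh3)4 with chloroacetic acid as an external nucleophile should give, by the same retentive 1,4-addition, the 6-O-chloroacetyl 15-alcohol F1. Thiourea and NaHCO3 remove the chloroacetate selectively to give the 6,15-diol ester F2. Fluoride then unmasks the hydroxy acid F3, whose γ-hydroxy acid closes (EDC·HCl, DMAP if needed) to rejoin the route at 30.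

Step 14. Intermolecular metathesis may outrun closure of the strained bridged ring, ruthenium hydrides may move the alkenes around the doubly allylic C7, and at the temperature needed the free C8 hydroxyl may lactonize onto the ester or chelate the carbene. Fallback: set out from 25 and cap the hydroxyl as the triethylsilyl ether F4 (Et3SiCl, imidazole). This removes the lactonization and chelation channels and allows more forcing metathesis, which gives the silyl-protected macrocycle F5. Buffered HF·pyridine then returns to the route at 26.

Step 13. Facial discrimination at the aldehyde by the remote quaternary C10 is likely to be poor, so that the syn adduct of the opposite absolute sense forms to a similar extent. β-Elimination of the furanone oxygen from the aldehyde may also compete before addition. Fallback: replace substrate control by catalyst control. Set out from 22 and acetylate it to the acetate F6. Copper-catalysed borylation with allylic transposition (CuCl, B2pin2, KOAc) gives the allylboronate F7, 2-(trimethylsilyl)ethyl (2E)-2-[(pinacolboryl)methyl]penta-2,4-dienoate. Its allylboration of 17 under a chiral phosphoric acid catalyst goes through a closed chair, in which the boronate geometry gives the 7,8-syn relationship and the catalyst chooses the aldehyde face. This returns to the route at 25.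

Step 8. Addition of the acetylide to the hindered α-silyloxy lactone may be incomplete or reversible, the lactolate may collapse early and add a second acetylide, and the vinyl epoxide may be opened by methoxide during the cyclization. Losses of the volatile alkyne add to this. Fallback: set out from 5 and lower the electrophile to the aldehyde level. iBu2AlH at −78 °C gives the lactol F8. Excess 13 adds to its open form to give the propargylic diol F9 (both carbinol epimers). MnO2 oxidizes only the propargylic alcohol and returns to the route at 14, from which the same methanolysis and cyclization lead to 16.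

## Further compounds

F1 | step 17 | 2-(trimethylsilyl)ethyl (4Z,6R,7R,8R,10R)-6-(chloroacetoxy)-3,10-epoxy-15-hydroxy-8-(2-methylprop-2-enoyloxy)-1-oxogermacra-2,4,11(13)-trien-12-oate | C=C(C)C(=O)O[C@@H]1C[C@@]2(C)OC(=CC2=O)/C(CO)=C\[C@@H](OC(=O)CCl)[C@@H]1C(=C)C(=O)OCC[Si](C)(C)C
F2 | step 17 | 2-(trimethylsilyl)ethyl (4Z,6R,7S,8R,10R)-3,10-epoxy-6,15-dihydroxy-8-(2-methylprop-2-enoyloxy)-1-oxogermacra-2,4,11(13)-trien-12-oate | C=C(C)C(=O)O[C@@H]1C[C@@]2(C)OC(=CC2=O)/C(CO)=C\[C@@H](O)[C@@H]1C(=C)C(=O)OCC[Si](C)(C)C
F3 | step 17 | (4Z,6R,7S,8R,10R)-3,10-epoxy-6,15-dihydroxy-8-(2-methylprop-2-enoyloxy)-1-oxogermacra-2,4,11(13)-trien-12-oic acid | C=C(C)C(=O)O[C@@H]1C[C@@]2(C)OC(=CC2=O)/C(CO)=C\[C@@H](O)[C@@H]1C(=C)C(=O)O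
F4 | step 14 | triethylsilyl ether of 25 | CC[Si](CC)(CC)O[C@H](C[C@@]1(C)OC(=CC1=O)[C@]2(CO2)C=C)[C@H](C=C)C(=C)C(=O)OCC[Si](C)(C)C
F5 | step 14 | 8-O-triethylsilyl ether of 26 | CC[Si](CC)(CC)O[C@@H]1C[C@@]2(C)OC(=CC2=O)[C@]3(CO3)/C=C\[C@@H]1C(=C)C(=O)OCC[Si](C)(C)C
F6 | step 13 | 2-(trimethylsilyl)ethyl 3-acetoxy-2-methylidenepent-4-enoate (racemic) | C=CC(OC(C)=O)C(=C)C(=O)OCC[Si](C)(C)C
F7 | step 13 | 2-(trimethylsilyl)ethyl (2E)-2-[(4,4,5,5-tetramethyl-1,3,2-dioxaborolan-2-yl)methyl]penta-2,4-dienoate | C=C/C=C(\CB1OC(C)(C)C(C)(C)O1)C(=O)OCC[Si](C)(C)C
F8 | step 8 | (3R)-3-methyl-3-(trimethylsilyloxy)oxolan-2-ol (both anomers) | OC1OCC[C@@]1(C)O[Si](C)(C)C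
F9 | step 8 | (4R)-1-[(2S)-2-ethenyloxiran-2-yl]-4-methyl-4-(trimethylsilyloxy)hex-1-yne-3,6-diol (both C3 epimers) | OCC[C@@](C)(O[Si](C)(C)C)C(O)C#C[C@@]1(C=C)CO1
A1 | alternative 1 | cis-decalin C3,C8-diol with C10 trimethylsilyl ether, O15 tert-butyldimethylsilyl ether and the trans lactone (one cis-diol isomer drawn) | O[C@]12C[C@](O[Si](C)(C)C)(C)C(=O)C[C@@]1(O)C(CO[Si](C)(C)C(C)(C)C)=C[C@H]1OC(=O)C(=C)[C@@H]12
A2 | alternative 1 | ten-membered 1,3,8-trione with Z C4=C5 and trans lactone | O=C1C[C@](O[Si](C)(C)C)(C)C(=O)CC(=O)/C(CO[Si](C)(C)C(C)(C)C)=C\[C@H]2OC(=O)C(=C)[C@@H]21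
A3 | alternative 2 | metathesis diene: furanone with 1,1-disubstituted C4 alkene, C6 vinyl 13-nor lactone, O8 triethylsilyl ether | CC[Si](CC)(CC)O[C@H](C[C@@]1(C)OC(=CC1=O)C(=C)CO[Si](C)(C)C(C)(C)C)[C@H]1CC(=O)O[C@@H]1C=C
A4 | alternative 2 | bridged furanone core with the 11,13-dihydro-13-nor lactone | CC[Si](CC)(CC)O[C@@H]1C[C@@]2(C)OC(=CC2=O)/C(CO[Si](C)(C)C(C)(C)C)=C\[C@H]2OC(=O)C[C@@H]21
A5 | alternative 3 | diisopropylsilyl-linked 3-silyloxyfuran and C8 enol ether | Cc1oc2cc1O[Si](C(C)C)(C(C)C)OC(=C)[C@H]1C(=C)C(=O)O[C@@H]1/C=C2/CO[Si](C)(C)C(C)(C)C
A6 | alternative 3 | 8-oxo furanoheliangolide core, O15 tert-butyldimethylsilyl ether | O=C1C[C@@]2(C)OC(=CC2=O)/C(CO[Si](C)(C)C(C)(C)C)=C\[C@H]2OC(=O)C(=C)[C@@H]21
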